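I started with an easy step. At 1.3 equiv of partner, the substrate is the limiting reagent, so the ceiling for product was 100% of the charge.

in all of them: substrate 0.25 M; free catalyst 2.9 mol%; added ligand 4.9 mM
- larch: partner 1.3 equiv; capture agent 0.025 M; the very flask that is asked about, followed so far
- flask: partner 1.30 equiv; capture agent 0.0250 M; time 2.0 d

larch run (percent of the substrate charged): time / h: product / % = 3.00: 47.5; 6.00: 60.3; 10.0: 69.8; 20.0: 76.3; 40.0: 78.8

(standard deviation of a reading: 1 percentage point)

* product, in percent of the substrate first charged, at 2.0 d
* what to do for the largest gain in product; "none" if nothing gains more than 2 percentage points (Tuesday's / Wednesday's / Saturday's / Thursday's / none)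
* product present, with what was taken out counted in, in percent of the substrate first charged, after Tuesday's
* product present, with what was taken out counted in, in percent of the substrate first charged, after Wednesday's

- Tuesday's: at 2.0 d add free catalyst, 100% of the amount charged, then wait 25 h
- Wednesday's: change nothing and wait 25 h more
- Saturday's: at 2.0 d take out 90% of the product then present, then wait 25 h
- Thursday's: at 2.0 d add partner, 50.0% of the amount charged, then wait 25 h

- what is taken out of product is counted as made
- additions bring no volume worth counting

The last reading, 78.8% at 40.0 h, was my floor, within the scatter. To lower the ceiling I worked with fractions left. From the product I reckoned the fraction of substrate left and the fraction of partner left, then took the logarithm of partner left over substrate left. If the rate is first order in each, this logarithm grows in step with catalyst activity, so I called it the work.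

The work read 0.427 at 10.0 h, 0.556 at 20.0 h and 0.619 at 40.0 h. Its mean rate fell. So the hours after 40.0 h should add less than their pro rata share of the last stretch. As read from these scattered readings, that put the work at 2.0 d below 0.645 and product below 79.7%.

Next I took the fall as steady. Each 10.0 h then multiplied the rate by 0.365. The work levelled at 0.629, a reading I called the flask's work budget. Turned back, it gave 79.2%, my figure for now and for waiting. Fresh catalyst at the full charge should add a second budget, giving 91.6%. That gain of 12 percentage points passes the margin.

The forecast gave 79.3%, inside my bracket. It chose Tuesday's, with 89.5% after it, lower than my figure, and 79.6% after waiting. Its ground was this: “the catalyst is dying with a half-life of about 7 h”.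

The flask gave 79.0%, below my upper bound and level with the floor within the scatter. The best choice was Tuesday's, with 91.2%, and waiting gave 79.1%.

    catalyst intermediate A → catalyst intermediate B (k = 0.440 /s)
    substrate + catalyst intermediate B ⇌ catalyst intermediate C (K = 7.50 /M, k = 0.0390 /M/s)
    partner + free catalyst ⇌ catalyst intermediate A (K = 0.460 /M, k = 0.0360 /M/s)
    catalyst intermediate C ⇌ free catalyst + product (K = 0.0700 M, k = 0.210 /s)
    capture agent + catalyst intermediate B → trapped intermediate (k = 0.00290 /M/s)
    free catalyst + added ligand ⇌ idle complex (K = 250 /M, k = 0.270 /M/s)

Reckoned from these results, the fresh catalyst added 0.595 of work, against the budget of 0.629. The scheme has the catalyst leaving the round by capture agent, first order in it. So for the neighbouring flask, with 0.10 M of capture agent, I divided the budget by 4.00. That left 0.157 of work, which turned back into 42.5% of product. The neighbouring flask gave 45.1%, with 55% of its substrate still unused.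

The data were generated by integration with constants of no real substance.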